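**Plan**

1. Retrosynthetic cuts, in order: the C4–O bond of the oxirane (C5–O displaces a C3/C4 cyclic sulfate), C3–O and C4–O (dihydroxylation of C3=C4), the C6 acetate and a C5/C6 acetal, C2–H (ketone reduction), C1–O (Rubottom oxidation), the C6–O bond (oxa-Michael addition), and last C5–O (dearomatisation of a phenol).
2. Enabling feature: in the six-membered carbocycle C5 is a fully substituted carbinol carbon (bearing C7H2OBz) lying 1,4 to the oxygenated C2, and O5 and O6 are cis on adjacent carbons. This is a para-quinol of 4-hydroxybenzyl benzoate whose hydroxyl has reached C6 across a one-carbon bridge, a cis-fused 1,3-dioxolane on C5/C6.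
3. Forward order of rings: the carbocycle comes from the arene (step 2), the dioxolane closes in step 3 and is opened in step 9, a temporary cyclic sulfate spans C3/C4 (step 12), and the oxirane closes last (step 13).
4. Stereochemistry: a chiral phosphoric acid chooses between the two enantiotopic enone carbons and so fixes C5 and C6. C1 (oxidation anti to C6–O), C2 (axial hydride), C3/C4 (osmylation anti to O5 and O2) and the inversion at C4 on ring closure follow by substrate control.

Key step: step 3

Convention: one ring numbering is used throughout: C1 (OAc in the target), C2 (OH), C3 (OH), C4 (oxirane CH), C5 (oxirane carbon bearing C7H2OBz), C6 (OAc). With the ring drawn flat and C1→C6 running clockwise, β is the face toward the viewer. In the target C1–OAc, C3–OH and C7 are β; C2–OH, C6–OAc and the oxirane oxygen are α.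

Assumption: the sense of induction of the phosphoric acid on this quinol cannot be predicted with certainty. (R)-TRIP is named for definiteness, and its commercially available mirror image is used unchanged if a first experiment shows the opposite sense.

**Route**

Step 1
Reactants: 1 4-hydroxybenzyl alcohol; 2 benzoic acid
Product: 3 4-hydroxybenzyl benzoate
Conditions: PPh3, DIAD, THF, 0 °C → rt
Reagents that add atoms: benzoic acid (2), O=C(O)c1ccccc1
Why: Mitsunobu esterification: the alkoxyphosphonium ion of the primary benzylic alcohol is displaced by benzoate while the much less acidic phenol is neither activated nor acylated, and the neutral medium spares the product the base-induced loss of benzoate through a quinone methide.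

Step 2
Reactants: 3 4-hydroxybenzyl benzoate
Product: 4 (1-hydroxy-4-oxocyclohexa-2,5-dien-1-yl)methyl benzoate (para-quinol, achiral)
Conditions: PhI(OAc)2, MeCN/H2O (3:1), 0 °C
Reagents that add atoms: water, O
Why: oxidative dearomatisation of a para-substituted phenol with a hypervalent iodine reagent: the phenol oxygen binds to iodine, water adds at the para carbon as iodobenzene leaves, and the cross-conjugated para-quinol should result with the benzoate untouched by the mildly acidic medium.

Step 3
Reactants: 4 para-quinol; 5 isobutyraldehyde
Product: 7 cis-fused dioxolane enone (C2 ketone; C3=C4; acetal oxygens α on C5 and C6; C7 β; isopropyl exo), via hemiacetal 6 (not isolated)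
Conditions: 5 (3 equiv), (R)-TRIP [(R)-3,3′-bis(2,4,6-triisopropylphenyl)-1,1′-binaphthyl-2,2′-diyl hydrogen phosphate] (5 mol%), CH2Cl2, 0 °C → rt
Reagents that add atoms: isobutyraldehyde (5), CC(C)C=O
Why: The phosphoric acid activates isobutyraldehyde so that the tertiary C5 hydroxyl adds reversibly to give hemiacetal 6, and the same catalyst then bridges the hemiacetal OH (through P=O) and the dienone carbonyl (through P–OH) while the hemiacetal oxygen adds to one enone β-carbon, after which the enol tautomerises to the C1 methylene. The closest known reaction type is the chiral phosphoric acid-catalysed acetalisation/oxa-Michael desymmetrisation of para-quinols and para-peroxyquinols with aldehydes. The 1,3-dioxolane closes 5-exo-trig, the C6=C1 double bond lying outside the new ring. C6 and C5 are set together by the catalyst's choice between the two enantiotopic β-carbons (C5 becomes stereogenic only once one arm has reacted), their cis relationship is enforced by the five-membered ring, and the acetal carbon is set by the preference of the isopropyl group for the exo (convex) side, the hemiacetal epimers interconverting before the ring closes. The step needs enantiotopic-group selectivity and mono-addition: the mirror symmetry of 4 makes the two arms differ only within the chiral ion pair, the single hydroxyl allows only one acetal to form, and the benzoate on C7 is remote and unreactive.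

Step 4
Reactants: 7 cis-fused dioxolane enone
Product: 8 trimethylsilyl dienol ether (C1=C2–OSiMe3, C3=C4; dioxolane unchanged)
Conditions: Me3SiCl, LiN(SiMe3)2, THF, −78 °C (in situ quench); crude product used directly
Reagents that add atoms: chlorotrimethylsilane, C[Si](C)(C)Cl
Why: kinetic silyl enol ether formation with in situ trapping: C1 holds the only enolisable hydrogens (C5 is quaternary, so no extended dienolate can form) and the lithium enolate is silylated on oxygen as fast as it is generated, before it can expel the C6 acetal oxygen in a retro-oxa-Michael elimination.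

Step 5
Reactants: 8 trimethylsilyl dienol ether
Product: 10 C1β-hydroxy enone, via silyloxy epoxide 9 (not isolated)
Conditions: DMDO, acetone/CH2Cl2, −78 → −20 °C; then aq. citric acid, THF, 0 °C
Reagents that add atoms: dimethyldioxirane, CC1(C)OO1
Why: Rubottom oxidation: the dioxirane epoxidises the electron-rich C1=C2 enol ether in preference to C3=C4 and does so on the convex β face, anti to the C6–O bond of the cis-fused dioxolane, so that acid opening of the silyloxy epoxide should leave the C1 hydroxyl β (trans to C6–O).

Step 6
Reactants: 10 C1β-hydroxy enone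
Product: 11 C1β-acetoxy enone
Conditions: Ac2O, pyridine, DMAP (cat.), CH2Cl2, 0 °C
Reagents that add atoms: acetic anhydride, CC(=O)OC(C)=O
Why: acetylation of a secondary alcohol with acetic anhydride under nucleophilic catalysis, run cold and briefly so that the α-acyloxy ketone is neither epimerised at C1 nor induced to eliminate the C6 oxygen.

Step 7
Reactants: 11 C1β-acetoxy enone
Product: 12 allylic alcohol (C1β-OAc, C2α-OH, C3=C4, dioxolane intact)
Conditions: NaBH4, CeCl3·7H2O, MeOH, −78 °C; AcOH quench
Reagents that add atoms: none
Why: Luche reduction: the cerium-modified borohydride attacks the enone carbonyl only in the 1,2 sense and axially from the convex β face of the half-chair in which the C1 acetate is pseudoequatorial, which should place the new C2 hydroxyl pseudoequatorial and α (trans to the C1 acetate), and the low temperature with an acidic quench prevents acetyl migration.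

Step 8
Reactants: 12 allylic alcohol
Product: 13 C2α benzyl ether
Conditions: BnOC(=NH)CCl3, TfOH (cat.), CH2Cl2/cyclohexane (1:2), 0 °C
Reagents that add atoms: benzyl 2,2,2-trichloroacetimidate, N=C(OCc1ccccc1)C(Cl)(Cl)Cl
Why: acid-catalysed O-benzylation with a trichloroacetimidate: the only free hydroxyl is alkylated without base, so the neighbouring C1 acetate cannot migrate, and the trace of anhydrous acid should not open the dioxolane.

Step 9
Reactants: 13 C2α benzyl ether
Product: 14 C5α,C6α-diol (C1β-OAc, C2α-OBn, C3=C4, tertiary C5-OH, secondary C6-OH)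
Conditions: TFA/H2O (9:1), CH2Cl2, 0 °C → rt
Reagents that add atoms: none
Why: acid-catalysed acetal hydrolysis: ring opening to the oxocarbenium ion of isobutyraldehyde releases the C5 and C6 hydroxyls with retention at both carbons, the benzyl ether and esters are stable to aqueous trifluoroacetic acid, and an acetyl shift between O1 and O6, should it occur, is made good in step 10.

Step 10
Reactants: 14 C5α,C6α-diol
Product: 15 C1β,C6α-diacetate with free tertiary C5α-OH
Conditions: Ac2O, pyridine, 0 °C → rt
Reagents that add atoms: acetic anhydride, CC(=O)OC(C)=O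
Why: chemoselective acetylation: without an acyl-transfer catalyst acetic anhydride in pyridine esterifies the secondary C6 hydroxyl and leaves the hindered tertiary C5 hydroxyl free for the later ring closure.

Step 11
Reactants: 15 diacetate
Product: 16 triol (C3β-OH, C4β-OH, C5α-OH; C1β-OAc, C2α-OBn, C6α-OAc)
Conditions: OsO4 (5 mol%), NMO, acetone/H2O (4:1), rt
Reagents that add atoms: N-methylmorpholine N-oxide, C[N+]1([O-])CCOCC1; water, O
Why: Upjohn dihydroxylation: OsO4 adds suprafacially to C3=C4 on the β face, anti to the pseudoaxial C5 hydroxyl and to the C2 benzyloxy group (the usual anti preference of osmylation next to allylic oxygen), which should set C3–OH and C4–OH both β, and no ester sits where it could migrate onto the new hydroxyls.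

Step 12
Reactants: 16 triol
Product: 18 C3/C4 cyclic sulfate (tertiary C5α-OH free), via cyclic sulfite 17 (not isolated)
Conditions: SOCl2, Et3N, CH2Cl2, 0 °C; then RuCl3·3H2O (cat.), NaIO4, MeCN/H2O, 0 °C
Reagents that add atoms: thionyl chloride, O=S(Cl)Cl; sodium periodate, [Na+].[O-]I(=O)(=O)=O
Why: two-stage cyclic sulfate synthesis: thionyl chloride can bridge only the cis C3/C4 diol (the C4 and C5 hydroxyls are trans-diaxial and the tertiary one is hindered), and RuO4 generated from RuCl3 and NaIO4 oxidises the sulfite to the sulfate faster than it attacks the benzyl ether.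

Step 13
Reactants: 18 cyclic sulfate
Product: 20 2-O-benzyl ether of the target, via epoxy sulfate sodium salt 19 (not isolated)
Conditions: NaN(SiMe3)2 (1.05 equiv), THF, −78 → 0 °C; then H2SO4 (cat.), H2O (1 equiv), THF, rt
Reagents that add atoms: none
Why: intramolecular Williamson-type opening of a cyclic sulfate (3-exo-tet): the C5 alkoxide is antiperiplanar to the axial C4–O bond and displaces it with inversion, which places the oxirane on the α face and leaves C3 as a β sulfate monoester, and this is then cleaved at sulfur by acid-catalysed hydrolysis with one equivalent of water, conditions the electron-poor oxirane should tolerate.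

Step 14
Reactants: 20 2-O-benzyl ether of the target
Product: 21 target CNP0171674.1
Conditions: H2 (1 atm), Pd/C, EtOAc, rt
Reagents that add atoms: none
Why: catalytic hydrogenolysis of a benzyl ether under neutral conditions, which avoids both acyl migration and Payne rearrangement of the epoxy alcohol and should leave the non-benzylic oxirane and the benzoate intact.

**Compound list**

1 | 4-hydroxybenzyl alcohol | OCc1ccc(O)cc1 | starting material
2 | benzoic acid | O=C(O)c1ccccc1 | starting material
3 | 4-hydroxybenzyl benzoate | O=C(OCc1ccc(O)cc1)c1ccccc1 | intermediate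
4 | (1-hydroxy-4-oxocyclohexa-2,5-dien-1-yl)methyl benzoate (para-quinol) | O=C1C=CC(O)(COC(=O)c2ccccc2)C=C1 | intermediate
5 | isobutyraldehyde (2-methylpropanal) | CC(C)C=O | starting material
6 | hemiacetal of 4 and 5, [1-(1-hydroxy-2-methylpropoxy)-4-oxocyclohexa-2,5-dien-1-yl]methyl benzoate (S at the hemiacetal carbon) | O=C1C=CC(COC(=O)c2ccccc2)(O[C@@H](C(C)C)O)C=C1 | intermediate
7 | cis-fused dioxolane enone, [(2S,3aR,7aR)-2-isopropyl-6-oxo-3a,6,7,7a-tetrahydro-1,3-benzodioxol-3a-yl]methyl benzoate (acetal oxygens α on C5 and C6, C7 β, isopropyl exo) | C1C(=O)C=C[C@]2(COC(=O)c3ccccc3)O[C@@H](C(C)C)O[C@H]12 | intermediate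
8 | trimethylsilyl dienol ether of 7 (C1=C2–OSiMe3, C3=C4) | C1=C(O[Si](C)(C)C)C=C[C@]2(COC(=O)c3ccccc3)O[C@@H](C(C)C)O[C@H]12 | intermediate
9 | silyloxy epoxide (β-oxirane across C1–C2 of 8, OSiMe3 on C2) | O1[C@H]2[C@]1(O[Si](C)(C)C)C=C[C@]3(COC(=O)c4ccccc4)O[C@@H](C(C)C)O[C@H]23 | intermediate
10 | C1β-hydroxy enone (hydroxyl trans to C6–O) | O[C@H]1C(=O)C=C[C@]2(COC(=O)c3ccccc3)O[C@@H](C(C)C)O[C@H]12 | intermediate
11 | C1β-acetoxy enone | CC(=O)O[C@H]1C(=O)C=C[C@]2(COC(=O)c3ccccc3)O[C@@H](C(C)C)O[C@H]12 | intermediate
12 | allylic alcohol (C1β-OAc, C2α-OH, C3=C4, dioxolane on C5/C6) | CC(=O)O[C@H]1[C@H](O)C=C[C@]2(COC(=O)c3ccccc3)O[C@@H](C(C)C)O[C@H]12 | intermediate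
13 | C2α benzyl ether of 12 | CC(=O)O[C@H]1[C@H](OCc3ccccc3)C=C[C@]2(COC(=O)c4ccccc4)O[C@@H](C(C)C)O[C@H]12 | intermediate
14 | C5α,C6α-diol (C1β-OAc, C2α-OBn, C3=C4, C7 β) | CC(=O)O[C@H]1[C@H](OCc2ccccc2)C=C[C@@](O)(COC(=O)c2ccccc2)[C@@H]1O | intermediate
15 | C1β,C6α-diacetate with free tertiary C5α-OH (C2α-OBn, C3=C4) | CC(=O)O[C@H]1[C@H](OCc2ccccc2)C=C[C@@](O)(COC(=O)c2ccccc2)[C@@H]1OC(C)=O | intermediate
16 | triol (C3β-OH, C4β-OH, C5α-OH; C1β-OAc, C2α-OBn, C6α-OAc) | CC(=O)O[C@H]1[C@H](OCc2ccccc2)[C@@H](O)[C@@H](O)[C@@](O)(COC(=O)c2ccccc2)[C@@H]1OC(C)=O | intermediate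
17 | C3/C4 cyclic sulfite of 16 (both oxygens β; mixture of epimers at sulfur) | CC(=O)O[C@H]1[C@H](OCc2ccccc2)[C@H]3OS(=O)O[C@H]3[C@@](O)(COC(=O)c2ccccc2)[C@@H]1OC(C)=O | intermediate
18 | C3/C4 cyclic sulfate of 16 (tertiary C5α-OH free) | CC(=O)O[C@H]1[C@H](OCc2ccccc2)[C@H]3OS(=O)(=O)O[C@H]3[C@@](O)(COC(=O)c2ccccc2)[C@@H]1OC(C)=O | intermediate
19 | sodium salt of the C3β sulfate monoester of the C4,C5 α-epoxide (C2α-OBn) | CC(=O)O[C@H]1[C@H](OCc2ccccc2)[C@@H](OS(=O)(=O)[O-])[C@@H]2O[C@]2(COC(=O)c2ccccc2)[C@@H]1OC(C)=O.[Na+] | intermediate
20 | 2-O-benzyl ether of the target (C3β-OH free, C4,C5 α-epoxide) | CC(=O)O[C@H]1[C@H](OCc2ccccc2)[C@@H](O)[C@@H]2O[C@]2(COC(=O)c2ccccc2)[C@@H]1OC(C)=O | intermediate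
21 | CNP0171674.1, [(1S,2R,3S,4R,5R,6S)-2,3-diacetoxy-4,5-dihydroxy-7-oxabicyclo[4.1.0]heptan-1-yl]methyl benzoate | CC(=O)O[C@H]1[C@H](O)[C@@H](O)[C@@H]2O[C@]2(COC(=O)c2ccccc2)[C@@H]1OC(C)=O | target

**Step count and risks**

Total step count: 14.
Longest linear sequence: 14 steps (1 → 21); the route is fully linear, 2 and 5 entering as single reagents.

Steps most likely to fail:

Step 3. The catalyst may discriminate poorly between the two enantiotopic enone arms, or reversible opening of the dioxolane under the acid may erode the enantiomeric purity. The fallback sets out from 4 and returns at 7. Quinol 4 would be combined with phenylboronic acid and a cinchona-alkaloid-derived amine–thiourea. The boronic acid hemiester formed at the C5 hydroxyl then transfers its B–OH oxygen to C6 in an amine-directed oxa-Michael addition, a reaction known for γ-hydroxy enones, to give the cis-fused cyclic phenylboronate F1. Exchange of boron onto pinacol would release the cis-diol enone F2, and acetalisation with 5 (PPTS, MgSO4, CH2Cl2) would give 7.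

Step 4. The C1 enolate may expel the C6 acetal oxygen before it is silylated (retro-oxa-Michael elimination), which erases C6 and returns achiral dienone material. The fallback sets out from 7 and returns at 11, replacing steps 4 to 6. Enone 7 would be heated with Mn(OAc)3·2H2O in benzene at reflux, a direct α′-acetoxylation of enones that proceeds through a manganese enolate and an α-keto radical and never generates an alkali-metal enolate. Acetate transfer is expected on the convex β face. This detour passes through no compound outside the list (F0).

Step 13. Acetyl or benzoyl transfer from O6 or O7 to the C5 alkoxide, attack of the base at sulfur, or acid opening of the new oxirane during hydrolysis of the sulfate monoester may intervene. The fallback sets out from 16 and returns at 20, replacing steps 12 and 13. The equatorial C3 hydroxyl of triol 16 would be silylated selectively (Et3SiCl, imidazole, DMF, −20 °C) to give the C3 triethylsilyl ether F3. The remaining secondary C4 hydroxyl would then be converted into the C4 methanesulfonate F4 (MsCl, Et3N, CH2Cl2, −20 °C). DBU would close the oxirane from the tertiary C5 hydroxyl with inversion at C4 to give the C3-silylated epoxide F5, and HF·pyridine in THF would remove the silyl group to give 20.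

Further compounds
F1 | step 3 | cis-fused cyclic phenylboronate of the C5,C6-diol enone (both oxygens α, C7 β) | C1C(=O)C=C[C@]2(COC(=O)c3ccccc3)OB(c3ccccc3)O[C@H]12
F2 | step 3 | cis-diol enone, (1,6-dihydroxy-4-oxocyclohex-2-en-1-yl)methyl benzoate (C5α-OH, C6α-OH) | C1C(=O)C=C[C@@](O)(COC(=O)c2ccccc2)[C@@H]1O
F0 | step 4 | none | none
F3 | step 13 | C3β triethylsilyl ether of triol 16 | CC(=O)O[C@H]1[C@H](OCc2ccccc2)[C@@H](O[Si](CC)(CC)CC)[C@@H](O)[C@@](O)(COC(=O)c2ccccc2)[C@@H]1OC(C)=O
F4 | step 13 | C4β methanesulfonate of F3 | CC(=O)O[C@H]1[C@H](OCc2ccccc2)[C@@H](O[Si](CC)(CC)CC)[C@@H](OS(C)(=O)=O)[C@@](O)(COC(=O)c2ccccc2)[C@@H]1OC(C)=O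
F5 | step 13 | C3β triethylsilyl ether of 20 (C4,C5 α-epoxide) | CC(=O)O[C@H]1[C@H](OCc2ccccc2)[C@@H](O[Si](CC)(CC)CC)[C@@H]2O[C@]2(COC(=O)c2ccccc2)[C@@H]1OC(C)=O
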